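## Analysis of the target

Target 31 (C30H22O15) is a linear phlorotannin pentamer: five benzene rings joined by four diaryl ether oxygens. The rings are lettered A to E from the 3,5-dihydroxyphenoxy end, and each ring is numbered from the carbon whose ether oxygen points toward ring A, so the links are A1–O–B1, B6–O–C1, C4–O–D1 and D6–O–E1. There is no stereocentre and no other element of chirality, so the problem is purely one of placing fifteen oxygens correctly on thirty ring carbons. The eleven free hydroxyls sit on phloroglucinol-type and 1,2,3,5-tetraoxygenated rings, which oxidise readily to quinones and react at every free ring position with electrophiles, so they must stay masked as ethers until the last step. The ether links differ in crowding: A1–O–B1 and C4–O–D1 have two ortho oxygens on one side only, whereas B6–O–C1 and D6–O–E1 have three ortho oxygens around the bridge. The difficulty is to form these congested ethers regioselectively on rings that offer no activation for substitution and that would make a metal-catalysed coupling of two ortho-substituted partners slow. The strategy rests on ring B: B1 and B4 carry para oxygens and B1 is flanked by the oxygenated carbons B2 and B6, which is the pattern of a hydroquinone oxygenated at both positions next to one hydroxyl. Such a hydroquinone is what thermal ring expansion of a 4-hydroxy-3-alkoxy-4-(1-oxyvinyl)cyclobutenone delivers, so ring B can be grown from a four-carbon squarate unit and a two-carbon vinyl ether that already hangs on the ring C oxygen.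

## Retrosynthetic reasoning

Target 31 is traced back to the fully O-alkylated pentamer 30 (ten methyl ethers and one isopropyl ether). Nothing is cut in the skeleton. The phenols are released only at the end because the free polyphenol tolerates neither oxidants, bases in air, nor metal catalysis. The forward step must cleave eleven alkyl–oxygen bonds and leave the four aryl–O–aryl bonds intact.

Pentamer 30 is cut at the bond between C4 and the D1 oxygen, giving the ring A–B–C triflate 24 and the ring D–E phenol 29. The cut is placed here because C4 has hydrogen on both sides, so it is the least hindered aryl carbon of any of the four links, and because it divides the molecule into a trimer and a dimer of similar size. The forward reaction is a palladium-catalysed aryl C–O coupling in which the crowded partner is the phenoxide, not the electrophile. The C4 oxygen of 24 is only a handle: triflate 24 comes from phenol 23, and 23 from benzyl ether 22.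

Phenol 29 is traced to aldehyde 27 by exchanging the D1 hydroxyl for a formyl group (peracid oxidation in the forward sense, through formate 28). Aldehyde 27 is cut at the D6–O bond into phenol 25 and fluoroaldehyde 26. The formyl group sits ortho to D6 and activates it for nucleophilic aromatic substitution, so the crowded D6–O–E1 ether is made without a metal, and the same formyl carbon then becomes the D1 oxygen.

Trimer 22 is cut at the bond between A1 and the B1 oxygen into phenol 20 and aryl iodide 21. Ring A has no ortho substituent, so all the crowding lies on the phenol side, which a copper-catalysed arylation tolerates. Phenol 20 is the B4 methyl ether of hydroquinone 19; the forward step has to distinguish the open B4 hydroxyl from the flanked B1 hydroxyl.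

Hydroquinone 19 is the point where ring B is taken apart. Its keto tautomer 18 is opened between B4 and B5 to dienylketene 17, and 17 is the ring-opened form of cyclobutenone 16. This removes ring B altogether and with it the need to couple anything to the crowded B6 and B1 positions: the B6–O–C1 ether is already present in 16 as an aryl vinyl ether. The forward reaction must open the four-membered ring with the vinyl group turned toward the ketene and close the six-membered ring onto the vinyl CH2.

Cyclobutenone 16 is cut at the future B1–B6 bond into vinyllithium 15 and semisquarate 14. The addition must go to the carbonyl next to the isopropoxy-bearing carbon, because that choice puts the isopropoxy group on B2. Vinyllithium 15 comes from stannane 11 by tin–lithium exchange, which avoids deprotonating the acidic ring and benzylic positions. Semisquarate 14 comes from squarate 12 through the mono-reduced hydroxyketone 13.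

Stannane 11 is traced to the terminal ynol ether 10 by removing tin and hydrogen across the triple bond. Ynol ether 10 goes back through acetylide 9 and chloroalkyne 8 to dichlorovinyl ether 7, and 7 is cut at the B6–O bond into phenol 4 and trichloroethylene 5, which reacts as dichloroacetylene 6. The two carbons of 5 become B5 and B6, and the hindered phenol oxygen is attached by addition to an alkyne, not by arylation.

Phenol 4 is traced to aldehyde 2 through formate 3 by the same formyl-to-hydroxyl exchange, and 2 is the benzyl ether of aldehyde 1. This fixes the hydroxyl between the two methoxy groups and the benzyloxy group para to it without any selectivity question.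

## Alternatives that were turned down

Alternative 1: Ring A would be made last, by a Diels–Alder reaction. The disconnection cuts A4–A5 and A6–A1. In the forward step 1,1-dimethoxy-3-(trimethylsilyloxy)buta-1,3-diene A1 would add to the methyl 3-aryloxypropiolate A2 of the ring B–C–D–E tetramer, and loss of methanol would aromatise the adduct to benzoate A3.
- For it: the regiochemistry follows from the polarisation of both partners, no metal is needed, and the A1–O–B1 ether would come from addition of the B1 phenoxide to an activated propiolate. On that one bond it is at least as strong as the copper-catalysed arylation of step 10.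
- Against it: ring A is the one ring that can simply be bought as 21. The propiolate A2 requires the whole B–C–D–E tetramer first, so the three crowded ethers B6–O–C1, C4–O–D1 and D6–O–E1 remain unsolved. A2 is a donor-substituted alkyne and a sluggish dienophile, and the diene A1 is sensitive to moisture. A3 carries an ester at A2 that costs a saponification and a decarboxylation, and a free hydroxyl that must be capped.
- Comparison: the chosen route gives up a metal-free ring A but constructs the most crowded ring and keeps ring A to one coupling step.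

Alternative 2: Ring E would be made by a (3+3) double Claisen condensation. The disconnection cuts E2–E3 and E5–E6. In the forward step dimethyl 3-oxopentanedioate A4 would condense through both α-carbons with the two ester groups of the aryloxymalonate A5, giving the trihydroxyisophthalate A6.
- For it: ring E arrives with its three hydroxyls free, the reagents are cheap, and the crowded D6–O–E1 ether would come from a plain O-alkylation of a phenol with a halomalonate. That is as good as the fluoride displacement of step 13.
- Against it: base removes the acidic α-hydrogen of A5 and so takes away the electrophilicity of its esters. A4 condenses with itself, and both Claisen steps are reversible until the ring aromatises. A6 has three free phenols and two esters, so decarboxylation and re-protection follow before any further coupling. The strategy also builds a terminal ring that is commercially available as 25 and does nothing for rings B and C.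
- Comparison: the chosen route reaches the same D–E fragment in two steps from 25 and 26 and spends its ring construction on ring B.

Alternative 3: Ring D would be made by a Danheiser benzannulation. The disconnection cuts D2–D3 and D4–D5. In the forward step the 3,4-bis(aryloxy)cyclobutenone A7 and ethoxyacetylene A8 would combine on heating, through a vinylketene, a (2+2) adduct and a dienylketene, to phenol A9.
- For it: the central ring forms with both ether oxygens in place, so neither the C4–O–D1 coupling of step 15 nor a separate D6–O–E1 step is needed. The ethoxy group lands meta to the new hydroxyl by the inherent regiochemistry. On the C–D junction this is stronger than the chosen route.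
- Against it: A7 is an unsymmetrical cyclobutenone with two different hindered aryloxy groups, one on an sp3 carbon next to the carbonyl. It has to be assembled regiospecifically from a squarate such as 12 at a lower oxidation level, which takes several uncertain steps before the key step. Its vinylketene is doubly donor-substituted and less reactive toward the ynol ether. Ring B would still be missing after the key step and would have to be attached by arylating the flanked C1 hydroxyl with an ortho-oxygenated ring B halide. That is the most crowded coupling the molecule offers.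
- Comparison: the chosen route accepts one palladium coupling at the uncrowded C4 position and avoids the B6–O–C1 coupling altogether.

Key step: step 8

Remark on the chemistry: 2,4,6-trimethoxyphenol 25 and 2-fluoro-4,6-dimethoxybenzaldehyde 26 are taken as catalogue compounds.

## Route

Step 1
Reactants: 1 4-hydroxy-2,6-dimethoxybenzaldehyde
Product: 2 4-(benzyloxy)-2,6-dimethoxybenzaldehyde
Conditions: BnBr, K2CO3, DMF, rt
Reagents that add atoms: benzyl bromide, BrCc1ccccc1
Why: Williamson etherification of the only hydroxyl; the aldehyde is inert to carbonate.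

Step 2
Reactants: 2 4-(benzyloxy)-2,6-dimethoxybenzaldehyde
Product: 4 4-(benzyloxy)-2,6-dimethoxyphenol, via aryl formate 3 (not isolated)
Conditions: mCPBA, CH2Cl2, 0 °C to rt; then K2CO3 (cat.), MeOH, rt
Reagents that add atoms: 3-chloroperoxybenzoic acid (mCPBA), OOC(=O)c1cccc(Cl)c1
Why: Baeyer–Villiger (Dakin-type) oxidation; the electron-rich trioxygenated aryl group migrates in the Criegee intermediate, and methanolysis of formate 3 frees the hydroxyl between the two methoxy groups with no regiochemical ambiguity.

Step 3
Reactants: 4 4-(benzyloxy)-2,6-dimethoxyphenol; 5 trichloroethylene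
Product: 7 5-(benzyloxy)-2-{[(E)-1,2-dichloroethenyl]oxy}-1,3-dimethoxybenzene, via dichloroacetylene 6 (not isolated)
Conditions: K2CO3, DMF, 70 °C
Reagents that add atoms: none
Why: Carbonate eliminates HCl from 5 to give 6 in the flask, and the phenoxide adds anti across it; this is the established preparation of aryl 1,2-dichlorovinyl ethers and the alkyne carbon is open even to a 2,6-disubstituted phenoxide.

Step 4
Reactants: 7 5-(benzyloxy)-2-{[(E)-1,2-dichloroethenyl]oxy}-1,3-dimethoxybenzene
Product: 10 5-(benzyloxy)-2-(ethynyloxy)-1,3-dimethoxybenzene, via chloroethynyl ether 8 (not isolated), via lithium acetylide 9 (not isolated)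
Conditions: n-BuLi (2.3 equiv), Et2O, −78 to −40 °C; then H2O, −78 °C
Reagents that add atoms: none
Why: Deprotonation and β-elimination of LiCl give 8, chlorine–lithium exchange gives 9, and protonation gives the terminal ynol ether, the standard dichlorovinyl ether route; the two ortho methoxy groups shield the ynol ether, which is used directly.

Step 5
Reactants: 10 5-(benzyloxy)-2-(ethynyloxy)-1,3-dimethoxybenzene
Product: 11 tributyl{1-[4-(benzyloxy)-2,6-dimethoxyphenoxy]ethenyl}stannane
Conditions: Bu3SnH, Pd(PPh3)4 (2 mol %), THF, 0 °C to rt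
Reagents that add atoms: tributyltin hydride, CCCC[SnH](CCCC)CCCC
Why: Syn hydrostannation catalysed by zerovalent palladium; with oxygen- and nitrogen-substituted alkynes the tin is delivered to the heteroatom-bearing carbon, which gives the 1-aryloxyvinylstannane.

Step 6
Reactants: 12 diisopropyl squarate
Product: 14 3-isopropoxycyclobut-3-ene-1,2-dione, via hydroxycyclobutenone 13 (not isolated)
Conditions: LiAlH(OtBu)3, THF, −78 to −20 °C; then 6 M HCl, CH2Cl2, rt
Reagents that add atoms: water, O
Why: The hindered hydride reduces one carbonyl only; acid then ionises the carbinol of 13 to an alkoxy-stabilised cyclobutenyl cation, water adds at the isopropoxy-bearing terminus and isopropanol is lost, the known preparation of alkyl semisquarates.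

Step 7
Reactants: 11 tributyl{1-[4-(benzyloxy)-2,6-dimethoxyphenoxy]ethenyl}stannane; 14 3-isopropoxycyclobut-3-ene-1,2-dione
Product: 16 4-hydroxy-3-isopropoxy-4-{1-[4-(benzyloxy)-2,6-dimethoxyphenoxy]ethenyl}cyclobut-2-en-1-one (racemic), via 1-aryloxyvinyllithium 15 (not isolated)
Conditions: n-BuLi (1.0 equiv), THF, −78 °C; then 14, −78 °C; aq. NH4Cl
Reagents that add atoms: none
Why: Tin–lithium exchange at −78 °C is much faster than deprotonation of the ring or benzyl C–H bonds; 15 adds 1,2 to the carbonyl next to the isopropoxy-bearing carbon because the other carbonyl is a vinylogous ester deactivated by that oxygen. The new carbinol stereocentre forms as a racemate and is destroyed in step 8.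

Step 8
Reactants: 16 4-hydroxy-3-isopropoxy-4-{1-[4-(benzyloxy)-2,6-dimethoxyphenoxy]ethenyl}cyclobut-2-en-1-one (racemic)
Product: 19 2-[4-(benzyloxy)-2,6-dimethoxyphenoxy]-6-isopropoxybenzene-1,4-diol, via dienylketene 17 (not isolated), via cyclohexadienone 18 (not isolated)
Conditions: toluene (degassed, 0.02 M), reflux, Ar
Reagents that add atoms: none
Why: Heating opens the cyclobutenone by conrotatory 4π electrocyclic cleavage of the bond between the carbonyl carbon and the carbinol carbon; the hydroxyl, the stronger donor, rotates outward and so places the aryloxyvinyl group on the ketene side in 17. A thermal disrotatory 6π electrocyclisation then joins the ketene carbon to the vinyl CH2 (the B4–B5 bond) and closes ring B as cyclohexadienone 18, which tautomerises irreversibly to the aromatic hydroquinone 19. This is the Moore rearrangement of 4-alkenyl-4-hydroxycyclobutenones, known for squarate adducts of simple and of α-oxygenated alkenyllithiums. No stereocentre is formed and the one in racemic 16 disappears. The constitution of 16 fixes the regiochemistry: the isopropoxy carbon becomes B2, the carbinol carbon B1, the ring CH B3, the ketene carbon B4, the vinyl CH2 B5 and the aryloxy-bearing vinyl carbon B6. The selectivity needed is outward rotation of the hydroxyl, since inward rotation would let it add to the ketene and give a furanone; the donor character of the hydroxyl secures it, and the unsubstituted CH2 terminus keeps the closure unhindered. Dilution and exclusion of oxygen suppress ketene dimerisation and oxidation of 19 to the quinone.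

Step 9
Reactants: 19 2-[4-(benzyloxy)-2,6-dimethoxyphenoxy]-6-isopropoxybenzene-1,4-diol
Product: 20 2-[4-(benzyloxy)-2,6-dimethoxyphenoxy]-6-isopropoxy-4-methoxyphenol
Conditions: MeI (1.05 equiv), K2CO3, acetone, rt, Ar
Reagents that add atoms: iodomethane, CI
Why: Williamson methylation with one equivalent; the B4 hydroxyl has two meta oxygens and no ortho substituent, so it is both more acidic and more accessible than the B1 hydroxyl, which is flanked by the isopropoxy and aryloxy groups.

Step 10
Reactants: 20 2-[4-(benzyloxy)-2,6-dimethoxyphenoxy]-6-isopropoxy-4-methoxyphenol; 21 1-iodo-3,5-dimethoxybenzene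
Product: 22 5-(benzyloxy)-2-[2-(3,5-dimethoxyphenoxy)-3-isopropoxy-5-methoxyphenoxy]-1,3-dimethoxybenzene
Conditions: CuI (10 mol %), picolinic acid (20 mol %), K3PO4, DMSO, 90 °C
Reagents that add atoms: none
Why: Ullmann-type O-arylation with a monovalent copper/picolinate catalyst, a system suited to 2,6-disubstituted phenols with unhindered aryl iodides; the iodide is used for easy activation, and 21 has no ortho substituent.

Step 11
Reactants: 22 5-(benzyloxy)-2-[2-(3,5-dimethoxyphenoxy)-3-isopropoxy-5-methoxyphenoxy]-1,3-dimethoxybenzene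
Product: 23 4-[2-(3,5-dimethoxyphenoxy)-3-isopropoxy-5-methoxyphenoxy]-3,5-dimethoxyphenol
Conditions: H2 (1 atm), Pd/C, EtOAc/MeOH, rt
Reagents that add atoms: none
Why: Hydrogenolysis of the benzyl ether; alkyl aryl and diaryl ethers are untouched.

Step 12
Reactants: 23 4-[2-(3,5-dimethoxyphenoxy)-3-isopropoxy-5-methoxyphenoxy]-3,5-dimethoxyphenol
Product: 24 4-[2-(3,5-dimethoxyphenoxy)-3-isopropoxy-5-methoxyphenoxy]-3,5-dimethoxyphenyl trifluoromethanesulfonate
Conditions: Tf2O, pyridine, CH2Cl2, 0 °C
Reagents that add atoms: trifluoromethanesulfonic anhydride, O=S(=O)(OS(=O)(=O)C(F)(F)F)C(F)(F)F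
Why: O-sulfonylation of the single, unhindered phenol; at 0 °C with pyridine the electron-rich rings are not attacked.

Step 13
Reactants: 25 2,4,6-trimethoxyphenol; 26 2-fluoro-4,6-dimethoxybenzaldehyde
Product: 27 2,4-dimethoxy-6-(2,4,6-trimethoxyphenoxy)benzaldehyde
Conditions: Cs2CO3, DMSO, 120 °C, Ar
Reagents that add atoms: none
Why: Nucleophilic aromatic substitution of fluoride ortho to the formyl group, which takes up the charge of the Meisenheimer intermediate; both methoxy groups are meta to the carbon attacked and do not push electrons onto it, and displacement of fluoride tolerates a 2,6-disubstituted phenoxide.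

Step 14
Reactants: 27 2,4-dimethoxy-6-(2,4,6-trimethoxyphenoxy)benzaldehyde
Product: 29 2,4-dimethoxy-6-(2,4,6-trimethoxyphenoxy)phenol, via aryl formate 28 (not isolated)
Conditions: mCPBA, CH2Cl2, 0 °C to rt; then K2CO3 (cat.), MeOH, rt
Reagents that add atoms: 3-chloroperoxybenzoic acid (mCPBA), OOC(=O)c1cccc(Cl)c1
Why: Baeyer–Villiger (Dakin-type) oxidation with migration of the trioxygenated aryl group, then methanolysis of formate 28; the formyl carbon that activated D6 in step 13 becomes the D1 hydroxyl.

Step 15
Reactants: 24 4-[2-(3,5-dimethoxyphenoxy)-3-isopropoxy-5-methoxyphenoxy]-3,5-dimethoxyphenyl trifluoromethanesulfonate; 29 2,4-dimethoxy-6-(2,4,6-trimethoxyphenoxy)phenol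
Product: 30 2-{4-[2-(3,5-dimethoxyphenoxy)-3-isopropoxy-5-methoxyphenoxy]-3,5-dimethoxyphenoxy}-1,5-dimethoxy-3-(2,4,6-trimethoxyphenoxy)benzene
Conditions: Pd(OAc)2 (5 mol %), tBuXPhos (2-di-tert-butylphosphino-2′,4′,6′-triisopropylbiphenyl, 7.5 mol %), K3PO4, toluene, 100 °C
Reagents that add atoms: none
Why: Buchwald–Hartwig-type diaryl ether synthesis; the triflate carbon C4 has no ortho substituent, the bulky biarylphosphine drives the C–O reductive elimination, and ortho-substituted phenoxides favour this step. Sparingly soluble K3PO4 in toluene keeps the phenoxide concentration low and limits attack at sulfur.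

Step 16
Reactants: 30 2-{4-[2-(3,5-dimethoxyphenoxy)-3-isopropoxy-5-methoxyphenoxy]-3,5-dimethoxyphenoxy}-1,5-dimethoxy-3-(2,4,6-trimethoxyphenoxy)benzene
Product: 31 2-[2-(3,5-dihydroxyphenoxy)-3,5-dihydroxyphenoxy]-5-[2,4-dihydroxy-6-(2,4,6-trihydroxyphenoxy)phenoxy]benzene-1,3-diol (CNP0018313.0)
Conditions: BBr3 (excess), CH2Cl2, −78 °C to rt; then H2O, Ar
Reagents that add atoms: none
Why: Lewis acid dealkylation; bromide attacks the methyl and isopropyl carbons of the boron-complexed ethers, whereas the diaryl ether oxygens are poor donors and have no alkyl carbon to lose. Aqueous work-up under argon hydrolyses the aryl borates.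

## Compound list

1 | 4-hydroxy-2,6-dimethoxybenzaldehyde | COc1cc(O)cc(OC)c1C=O | starting material
2 | 4-(benzyloxy)-2,6-dimethoxybenzaldehyde | COc1cc(OCc2ccccc2)cc(OC)c1C=O | intermediate
3 | 4-(benzyloxy)-2,6-dimethoxyphenyl formate | COc1cc(OCc2ccccc2)cc(OC)c1OC=O | intermediate
4 | 4-(benzyloxy)-2,6-dimethoxyphenol | COc1cc(OCc2ccccc2)cc(OC)c1O | intermediate
5 | trichloroethylene | ClC=C(Cl)Cl | starting material
6 | dichloroacetylene | ClC#CCl | intermediate
7 | 5-(benzyloxy)-2-{[(E)-1,2-dichloroethenyl]oxy}-1,3-dimethoxybenzene | COc1cc(OCc2ccccc2)cc(OC)c1O/C(Cl)=C\Cl | intermediate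
8 | 5-(benzyloxy)-2-[(chloroethynyl)oxy]-1,3-dimethoxybenzene | COc1cc(OCc2ccccc2)cc(OC)c1OC#CCl | intermediate
9 | {[4-(benzyloxy)-2,6-dimethoxyphenoxy]ethynyl}lithium | COc1cc(OCc2ccccc2)cc(OC)c1OC#C[Li] | intermediate
10 | 5-(benzyloxy)-2-(ethynyloxy)-1,3-dimethoxybenzene | COc1cc(OCc2ccccc2)cc(OC)c1OC#C | intermediate
11 | tributyl{1-[4-(benzyloxy)-2,6-dimethoxyphenoxy]ethenyl}stannane | CCCC[Sn](CCCC)(CCCC)C(=C)Oc1c(OC)cc(OCc2ccccc2)cc1OC | intermediate
12 | diisopropyl squarate (3,4-diisopropoxycyclobut-3-ene-1,2-dione) | CC(C)OC1=C(OC(C)C)C(=O)C1=O | starting material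
13 | 4-hydroxy-2,3-diisopropoxycyclobut-2-en-1-one (racemic) | CC(C)OC1=C(OC(C)C)C(O)C1=O | intermediate
14 | 3-isopropoxycyclobut-3-ene-1,2-dione | CC(C)OC1=CC(=O)C1=O | intermediate
15 | {1-[4-(benzyloxy)-2,6-dimethoxyphenoxy]ethenyl}lithium | [Li]C(=C)Oc1c(OC)cc(OCc2ccccc2)cc1OC | intermediate
16 | 4-hydroxy-3-isopropoxy-4-{1-[4-(benzyloxy)-2,6-dimethoxyphenoxy]ethenyl}cyclobut-2-en-1-one (racemic) | CC(C)OC1=CC(=O)C1(O)C(=C)Oc1c(OC)cc(OCc2ccccc2)cc1OC | intermediate
17 | (3Z)-5-[4-(benzyloxy)-2,6-dimethoxyphenoxy]-4-hydroxy-3-isopropoxyhexa-1,3,5-trien-1-one | O=C=C/C(OC(C)C)=C(/O)C(=C)Oc1c(OC)cc(OCc2ccccc2)cc1OC | intermediate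
18 | 5-[4-(benzyloxy)-2,6-dimethoxyphenoxy]-4-hydroxy-3-isopropoxycyclohexa-2,4-dien-1-one | O=C1CC(Oc2c(OC)cc(OCc3ccccc3)cc2OC)=C(O)C(OC(C)C)=C1 | intermediate
19 | 2-[4-(benzyloxy)-2,6-dimethoxyphenoxy]-6-isopropoxybenzene-1,4-diol | CC(C)Oc1cc(O)cc(Oc2c(OC)cc(OCc3ccccc3)cc2OC)c1O | intermediate
20 | 2-[4-(benzyloxy)-2,6-dimethoxyphenoxy]-6-isopropoxy-4-methoxyphenol | CC(C)Oc1cc(OC)cc(Oc2c(OC)cc(OCc3ccccc3)cc2OC)c1O | intermediate
21 | 1-iodo-3,5-dimethoxybenzene | COc1cc(I)cc(OC)c1 | starting material
22 | 5-(benzyloxy)-2-[2-(3,5-dimethoxyphenoxy)-3-isopropoxy-5-methoxyphenoxy]-1,3-dimethoxybenzene | CC(C)Oc1cc(OC)cc(Oc2c(OC)cc(OCc3ccccc3)cc2OC)c1Oc1cc(OC)cc(OC)c1 | intermediate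
23 | 4-[2-(3,5-dimethoxyphenoxy)-3-isopropoxy-5-methoxyphenoxy]-3,5-dimethoxyphenol | CC(C)Oc1cc(OC)cc(Oc2c(OC)cc(O)cc2OC)c1Oc1cc(OC)cc(OC)c1 | intermediate
24 | 4-[2-(3,5-dimethoxyphenoxy)-3-isopropoxy-5-methoxyphenoxy]-3,5-dimethoxyphenyl trifluoromethanesulfonate | CC(C)Oc1cc(OC)cc(Oc2c(OC)cc(OS(=O)(=O)C(F)(F)F)cc2OC)c1Oc1cc(OC)cc(OC)c1 | intermediate
25 | 2,4,6-trimethoxyphenol | COc1cc(OC)c(O)c(OC)c1 | starting material
26 | 2-fluoro-4,6-dimethoxybenzaldehyde | COc1cc(F)c(C=O)c(OC)c1 | starting material
27 | 2,4-dimethoxy-6-(2,4,6-trimethoxyphenoxy)benzaldehyde | COc1cc(OC)c(C=O)c(Oc2c(OC)cc(OC)cc2OC)c1 | intermediate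
28 | 2,4-dimethoxy-6-(2,4,6-trimethoxyphenoxy)phenyl formate | COc1cc(OC)c(OC=O)c(Oc2c(OC)cc(OC)cc2OC)c1 | intermediate
29 | 2,4-dimethoxy-6-(2,4,6-trimethoxyphenoxy)phenol | COc1cc(OC)c(O)c(Oc2c(OC)cc(OC)cc2OC)c1 | intermediate
30 | 2-{4-[2-(3,5-dimethoxyphenoxy)-3-isopropoxy-5-methoxyphenoxy]-3,5-dimethoxyphenoxy}-1,5-dimethoxy-3-(2,4,6-trimethoxyphenoxy)benzene | CC(C)Oc1cc(OC)cc(Oc2c(OC)cc(Oc3c(OC)cc(OC)cc3Oc3c(OC)cc(OC)cc3OC)cc2OC)c1Oc1cc(OC)cc(OC)c1 | intermediate
31 | 2-[2-(3,5-dihydroxyphenoxy)-3,5-dihydroxyphenoxy]-5-[2,4-dihydroxy-6-(2,4,6-trihydroxyphenoxy)phenoxy]benzene-1,3-diol (CNP0018313.0) | Oc1cc(O)cc(Oc2c(O)cc(O)cc2Oc2c(O)cc(Oc3c(O)cc(O)cc3Oc3c(O)cc(O)cc3O)cc2O)c1 | target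

## Step count and least certain steps

Total: 16 steps. Longest linear sequence: 13 steps (steps 1–5, 7–12, 15 and 16). Step 6 and steps 13–14 are side branches.

Step 8 (key step). Three processes can spoil it: inward rotation of the hydroxyl, followed by its addition to the ketene to give a furanone; acid-promoted hydrolysis of the aryl vinyl ether before or during heating; and air oxidation of the hydroquinone to the quinone. The fallback abandons the squarate and makes ring B by fluoride displacement and formyl-to-hydroxyl exchange, setting out from 26 and 4 and rejoining the route at 20. BCl3 in CH2Cl2 cleaves the methoxy group ortho to the formyl group of 26 by chelation and gives 2-fluoro-6-hydroxy-4-methoxybenzaldehyde F1. Alkylation with 2-bromopropane and K2CO3 in DMF gives 2-fluoro-6-isopropoxy-4-methoxybenzaldehyde F2. Phenol 4 displaces the fluoride of F2 (Cs2CO3, DMSO, 120 °C) to give 2-[4-(benzyloxy)-2,6-dimethoxyphenoxy]-6-isopropoxy-4-methoxybenzaldehyde F3. Oxidation with mCPBA gives 2-[4-(benzyloxy)-2,6-dimethoxyphenoxy]-6-isopropoxy-4-methoxyphenyl formate F4, whose methanolysis (K2CO3, MeOH) gives 20.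

Step 15. The phenoxide of 29 may attack the sulfur of triflate 24 and return phenol 23, or transmetalation of this very hindered phenoxide may be so slow that the arylpalladium intermediate is reduced. The fallback replaces the palladium coupling by an oxidative copper coupling, setting out from 24 and rejoining at 30. Miyaura borylation of 24 (bis(pinacolato)diboron, Pd(dppf)Cl2, KOAc, dioxane, 80 °C) gives 2-{4-[2-(3,5-dimethoxyphenoxy)-3-isopropoxy-5-methoxyphenoxy]-3,5-dimethoxyphenyl}-4,4,5,5-tetramethyl-1,3,2-dioxaborolane F5. Cleavage with NaIO4 and NH4OAc in aqueous acetone gives {4-[2-(3,5-dimethoxyphenoxy)-3-isopropoxy-5-methoxyphenoxy]-3,5-dimethoxyphenyl}boronic acid F6. Chan–Evans–Lam coupling of F6 with 29 (Cu(OAc)2, pyridine, 4 Å molecular sieves, CH2Cl2, air, rt), a reaction that accepts phenols with two ortho substituents, gives 30.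

Step 5. Tin may be delivered in part to the terminal carbon, and the terminal ynol ether may oligomerise on the catalyst before it is hydrostannated. The fallback replaces hydrostannation and tin–lithium exchange by hydrobromination and bromine–lithium exchange, setting out from 10 and rejoining at 15. Markovnikov addition of anhydrous HBr (1 equiv, CH2Cl2, −78 °C) gives 5-(benzyloxy)-2-[(1-bromoethenyl)oxy]-1,3-dimethoxybenzene F7, and t-BuLi (2 equiv, THF, −78 °C) converts F7 into 15, which is used in step 7 as before.

Step 9. Double methylation, or oxidation of the hydroquinone under basic conditions, would consume 19. The fallback differentiates the two oxygens before ring B exists, setting out from 16 and rejoining at 20. Silylation of 16 (TBSOTf, 2,6-lutidine, CH2Cl2, −78 °C) gives 4-[(tert-butyldimethylsilyl)oxy]-3-isopropoxy-4-{1-[4-(benzyloxy)-2,6-dimethoxyphenoxy]ethenyl}cyclobut-2-en-1-one F8. Thermolysis of F8 in toluene keeps the silyl group on the B1 oxygen and gives 3-[4-(benzyloxy)-2,6-dimethoxyphenoxy]-4-[(tert-butyldimethylsilyl)oxy]-5-isopropoxyphenol F9. Methylation (MeI, K2CO3, acetone) gives tert-butyl{2-[4-(benzyloxy)-2,6-dimethoxyphenoxy]-6-isopropoxy-4-methoxyphenoxy}dimethylsilane F10, and TBAF in THF gives 20.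

Step 16. Eleven ethers must be cleaved, so incomplete dealkylation can leave a mixture of partly alkylated congeners, and the free polyphenol can oxidise during chromatography. The fallback changes the end-game to derivatise, purify and release, setting out from 30 and rejoining at 31. The crude BBr3 product is acetylated (Ac2O, pyridine) to 2-[2-(3,5-diacetoxyphenoxy)-3,5-diacetoxyphenoxy]-5-[2,4-diacetoxy-6-(2,4,6-triacetoxyphenoxy)phenoxy]-1,3-phenylene diacetate F11. F11 is stable and can be purified, and acid methanolysis (HCl in MeOH, argon) then gives 31.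

## Further compounds

F1 | step 8 | 2-fluoro-6-hydroxy-4-methoxybenzaldehyde | COc1cc(O)c(C=O)c(F)c1
F2 | step 8 | 2-fluoro-6-isopropoxy-4-methoxybenzaldehyde | COc1cc(F)c(C=O)c(OC(C)C)c1
F3 | step 8 | 2-[4-(benzyloxy)-2,6-dimethoxyphenoxy]-6-isopropoxy-4-methoxybenzaldehyde | COc1cc(OC(C)C)c(C=O)c(Oc2c(OC)cc(OCc3ccccc3)cc2OC)c1
F4 | step 8 | 2-[4-(benzyloxy)-2,6-dimethoxyphenoxy]-6-isopropoxy-4-methoxyphenyl formate | COc1cc(OC(C)C)c(OC=O)c(Oc2c(OC)cc(OCc3ccccc3)cc2OC)c1
F5 | step 15 | 2-{4-[2-(3,5-dimethoxyphenoxy)-3-isopropoxy-5-methoxyphenoxy]-3,5-dimethoxyphenyl}-4,4,5,5-tetramethyl-1,3,2-dioxaborolane | CC(C)Oc1cc(OC)cc(Oc2c(OC)cc(B3OC(C)(C)C(C)(C)O3)cc2OC)c1Oc1cc(OC)cc(OC)c1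
F6 | step 15 | {4-[2-(3,5-dimethoxyphenoxy)-3-isopropoxy-5-methoxyphenoxy]-3,5-dimethoxyphenyl}boronic acid | CC(C)Oc1cc(OC)cc(Oc2c(OC)cc(B(O)O)cc2OC)c1Oc1cc(OC)cc(OC)c1
F7 | step 5 | 5-(benzyloxy)-2-[(1-bromoethenyl)oxy]-1,3-dimethoxybenzene | BrC(=C)Oc1c(OC)cc(OCc2ccccc2)cc1OC
F8 | step 9 | 4-[(tert-butyldimethylsilyl)oxy]-3-isopropoxy-4-{1-[4-(benzyloxy)-2,6-dimethoxyphenoxy]ethenyl}cyclobut-2-en-1-one (racemic) | CC(C)OC1=CC(=O)C1(O[Si](C)(C)C(C)(C)C)C(=C)Oc1c(OC)cc(OCc2ccccc2)cc1OC
F9 | step 9 | 3-[4-(benzyloxy)-2,6-dimethoxyphenoxy]-4-[(tert-butyldimethylsilyl)oxy]-5-isopropoxyphenol | CC(C)Oc1cc(O)cc(Oc2c(OC)cc(OCc3ccccc3)cc2OC)c1O[Si](C)(C)C(C)(C)C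
F10 | step 9 | tert-butyl{2-[4-(benzyloxy)-2,6-dimethoxyphenoxy]-6-isopropoxy-4-methoxyphenoxy}dimethylsilane | CC(C)Oc1cc(OC)cc(Oc2c(OC)cc(OCc3ccccc3)cc2OC)c1O[Si](C)(C)C(C)(C)C
F11 | step 16 | 2-[2-(3,5-diacetoxyphenoxy)-3,5-diacetoxyphenoxy]-5-[2,4-diacetoxy-6-(2,4,6-triacetoxyphenoxy)phenoxy]-1,3-phenylene diacetate | CC(=O)Oc1cc(OC(C)=O)cc(Oc2c(OC(C)=O)cc(OC(C)=O)cc2Oc2c(OC(C)=O)cc(Oc3c(OC(C)=O)cc(OC(C)=O)cc3Oc3c(OC(C)=O)cc(OC(C)=O)cc3OC(C)=O)cc2OC(C)=O)c1
A1 | alternative 1 | 1,1-dimethoxy-3-(trimethylsilyloxy)buta-1,3-diene | COC(OC)=CC(=C)O[Si](C)(C)C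
A2 | alternative 1 | methyl 3-{2-[4-(2,4-dimethoxy-6-(2,4,6-trimethoxyphenoxy)phenoxy)-2,6-dimethoxyphenoxy]-4,6-dimethoxyphenoxy}prop-2-ynoate | COC(=O)C#COc1c(OC)cc(OC)cc1Oc1c(OC)cc(Oc2c(OC)cc(OC)cc2Oc2c(OC)cc(OC)cc2OC)cc1OC
A3 | alternative 1 | methyl 2-{2-[4-(2,4-dimethoxy-6-(2,4,6-trimethoxyphenoxy)phenoxy)-2,6-dimethoxyphenoxy]-4,6-dimethoxyphenoxy}-4-hydroxy-6-methoxybenzoate | COC(=O)c1c(OC)cc(O)cc1Oc1c(OC)cc(OC)cc1Oc1c(OC)cc(Oc2c(OC)cc(OC)cc2Oc2c(OC)cc(OC)cc2OC)cc1OC
A4 | alternative 2 | dimethyl 3-oxopentanedioate | COC(=O)CC(=O)CC(=O)OC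
A5 | alternative 2 | dimethyl 2-[2-(benzyloxy)-3,5-dimethoxyphenoxy]malonate | COC(=O)C(Oc1cc(OC)cc(OC)c1OCc1ccccc1)C(=O)OC
A6 | alternative 2 | dimethyl 5-[2-(benzyloxy)-3,5-dimethoxyphenoxy]-2,4,6-trihydroxyisophthalate | COC(=O)c1c(O)c(C(=O)OC)c(O)c(Oc2cc(OC)cc(OC)c2OCc2ccccc2)c1O
A7 | alternative 3 | 4-[4-(benzyloxy)-3,5-dimethoxyphenoxy]-3-(2,4,6-trimethoxyphenoxy)cyclobut-2-en-1-one (racemic) | O=C1C=C(Oc2c(OC)cc(OC)cc2OC)C1Oc1cc(OC)c(OCc2ccccc2)c(OC)c1
A8 | alternative 3 | ethoxyacetylene | CCOC#C
A9 | alternative 3 | 2-[4-(benzyloxy)-3,5-dimethoxyphenoxy]-5-ethoxy-3-(2,4,6-trimethoxyphenoxy)phenol | CCOc1cc(O)c(Oc2cc(OC)c(OCc3ccccc3)c(OC)c2)c(Oc2c(OC)cc(OC)cc2OC)c1
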